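**Retrosynthetic overview**
- Last bond, C1–C10: a nickel/chromium-catalysed alkenyl iodide–aldehyde coupling closes the ten-membered carbocycle and creates the C1 carbinol next to the exocyclic methylene.
- Before that: C6–O angeloylation, and the C6–C7 bond by zinc Barbier union of fragment A (bromomethyl butenolide, C7–C14) with fragment B (epoxy aldehyde, C1–C6 and C15); this gives the α-methylene lactone and sets C6 and C7.
- Fragment A: butenolide by ring-closing metathesis of a branched allylic 2-(bromomethyl)acrylate whose C8–O bond and stereocentre come from an enantioselective palladium-catalysed allylic C–H acyloxylation; alkenylsilane to alkenyl iodide.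
- Fragment B: zirconium-catalysed carboalumination (E-olefin), Sharpless epoxidation (C4, C5), oxidation.
- Ring order: oxirane (fragment B) and butenolide (fragment A) first, the ten-membered ring last.

Assumption: locants C1–C15 follow germacrane numbering of the target (ring C1–C10, lactone C11–C13 on C7/C8, exocyclic CH2 C14 on C10, methyl C15 on C4), in which the target is (1S,4R,5R,6S,7R,8S); chiral ligands and catalysts are taken as available reagents.

**Fragment A**

Step 1
Reactants: 1 (1-bromoethenyl)trimethylsilane; 2 but-3-en-1-ylmagnesium bromide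
Product: 3 trimethyl(hexa-1,5-dien-2-yl)silane
Conditions: PdCl2(dppf) (1 mol%), THF, 0 °C to rt
Reagents that add atoms: none
Why: Kumada–Corriu cross-coupling of an alkenyl bromide with a primary alkyl Grignard reagent, the wide-bite-angle diphosphine favouring reductive elimination over β-hydride elimination; no stereocentre is formed.

Step 2
Reactants: 3 trimethyl(hexa-1,5-dien-2-yl)silane; 4 2-(bromomethyl)prop-2-enoic acid
Product: 5 (3S)-5-(trimethylsilyl)hexa-1,5-dien-3-yl 2-(bromomethyl)prop-2-enoate
Conditions: Pd(OAc)2 (10 mol%), chiral tert-butylsulfinyl–olefin hybrid ligand (12 mol%), 2,6-dimethyl-1,4-benzoquinone (1.5 equiv), 4 Å MS, 1,4-dioxane, 45 °C, no added base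
Reagents that add atoms: none
Why: Proposed new method: enantioselective branched allylic C–H acyloxylation, in which the sulfoxide arm of the ligand assists electrophilic cleavage of the terminal allylic C8–H bond by the divalent palladium carboxylate to give a π-allylpalladium carboxylate (the hindered 1,1-disubstituted alkenylsilane does not engage), the tethered π-acidic olefin arm then takes the role that benzoquinone plays in the racemic reaction and triggers inner-sphere C–O reductive elimination at the internal allyl terminus while the chiral ligand is still bound, so that C8 is set (S) by discrimination between rapidly π–σ–π-equilibrating allyl complexes (ligand antipode chosen accordingly) and the quinone only reoxidises zerovalent palladium; the closest known reaction type is the racemic palladium/bis-sulfoxide-catalysed branch-selective allylic C–H esterification of terminal olefins with carboxylic acids and its modestly enantioselective variant with a chiral Lewis acid co-catalyst.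

Step 3
Reactants: 5 (3S)-5-(trimethylsilyl)hexa-1,5-dien-3-yl 2-(bromomethyl)prop-2-enoate
Product: 6 (5S)-3-(bromomethyl)-5-[2-(trimethylsilyl)prop-2-en-1-yl]furan-2(5H)-one
Conditions: second-generation Hoveyda–Grubbs catalyst (5 mol%), toluene (0.01 M), 80 °C
Reagents that add atoms: none
Why: Ring-closing metathesis between the vinyl group and the acrylate olefin forms the butenolide (C7=C11) with loss of ethene, the 1,1-disubstituted alkenylsilane being inert and C8 untouched.

Step 4
Reactants: 6 (5S)-3-(bromomethyl)-5-[2-(trimethylsilyl)prop-2-en-1-yl]furan-2(5H)-one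
Product: 7 (5S)-3-(bromomethyl)-5-(2-iodoprop-2-en-1-yl)furan-2(5H)-one
Conditions: N-iodosuccinimide (1.3 equiv), MeCN/ClCH2CN (4:1), 0 °C to rt, dark
Reagents that add atoms: N-iodosuccinimide (O=C1CCC(=O)N1I)
Why: Electrophilic ipso-iododesilylation of the 2-silyl-1-alkene gives the 2-iodo-1-alkene needed for the nickel/chromium coupling, while the electron-poor butenolide olefin and the allylic bromide do not react.

**Fragment B**

Step 5
Reactants: 8 pent-4-yn-1-ol
Product: 9 triethyl(pent-4-yn-1-yloxy)silane
Conditions: Et3SiCl, imidazole, CH2Cl2, 0 °C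
Reagents that add atoms: chlorotriethylsilane (CC[Si](Cl)(CC)CC)
Why: Standard silylation; the primary triethylsilyl ether survives the following steps and can later be oxidised directly to the aldehyde.

Step 6
Reactants: 9 triethyl(pent-4-yn-1-yloxy)silane
Product: 11 (2E)-3-methyl-6-[(triethylsilyl)oxy]hex-2-en-1-ol, via alkenyldimethylalane 10 (not isolated)
Conditions: Me3Al (2.5 equiv), Cp2ZrCl2 (0.25 equiv), CH2Cl2, 0 °C to rt; then n-BuLi, (CH2O)n, THF, −78 °C to rt
Reagents that add atoms: trimethylaluminium (C[Al](C)C); paraformaldehyde (C=O as formaldehyde)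
Why: Negishi zirconium-catalysed syn-carboalumination adds methyl (C15) and aluminium cis across the alkyne, and trapping of the alanate with formaldehyde (C6) retains the geometry, so the E-trisubstituted olefin is set.

Step 7
Reactants: 11 (2E)-3-methyl-6-[(triethylsilyl)oxy]hex-2-en-1-ol
Product: 12 [(2R,3R)-3-methyl-3-{3-[(triethylsilyl)oxy]propyl}oxiran-2-yl]methanol
Conditions: Ti(OiPr)4 (10 mol%), D-(−)-diethyl tartrate (12 mol%), t-BuOOH (2 equiv), 4 Å MS, CH2Cl2, −20 °C
Reagents that add atoms: tert-butyl hydroperoxide (CC(C)(C)OO)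
Why: Sharpless asymmetric epoxidation of a geraniol-type allylic alcohol; the D-(−)-tartrate delivers oxygen to the face that gives (2R,3R), which is C5(R) and C4(R) of the target (L-(+)-tartrate gives 2S,3S in this series).

Step 8
Reactants: 12 [(2R,3R)-3-methyl-3-{3-[(triethylsilyl)oxy]propyl}oxiran-2-yl]methanol
Product: 13 (2S,3R)-3-methyl-3-{3-[(triethylsilyl)oxy]propyl}oxirane-2-carbaldehyde
Conditions: PhI(OAc)2 (1.1 equiv), TEMPO (10 mol%), CH2Cl2, rt
Reagents that add atoms: none
Why: Oxoammonium-mediated oxidation of the primary alcohol stops at the aldehyde and leaves the epoxide and silyl ether intact; the descriptor at the oxirane CH changes to S only because the formyl group now outranks the ring carbon.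

**Angeloyl donor**

Step 9
Reactants: 14 angelic acid, (2Z)-2-methylbut-2-enoic acid
Product: 15 (2Z)-2-methylbut-2-enoic 2,4,6-trichlorobenzoic anhydride
Conditions: 2,4,6-trichlorobenzoyl chloride (1.0 equiv), Et3N (1.1 equiv), toluene, rt; filtered and used as a toluene solution
Reagents that add atoms: 2,4,6-trichlorobenzoyl chloride (O=C(Cl)c1c(Cl)cc(Cl)cc1Cl)
Why: Yamaguchi-type mixed anhydride formation activates angelic acid without a nucleophilic catalyst, so the Z-olefin is not isomerised.

**Union and endgame**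

Step 10
Reactants: 7 (5S)-3-(bromomethyl)-5-(2-iodoprop-2-en-1-yl)furan-2(5H)-one; 13 (2S,3R)-3-methyl-3-{3-[(triethylsilyl)oxy]propyl}oxirane-2-carbaldehyde
Product: 17 (4S,5S)-4-{(S)-hydroxy[(2R,3R)-3-methyl-3-{3-[(triethylsilyl)oxy]propyl}oxiran-2-yl]methyl}-5-(2-iodoprop-2-en-1-yl)-3-methylideneoxolan-2-one, via allylzinc bromide 16 (not isolated)
Conditions: Zn dust (3 equiv), THF/sat. aq NH4Cl (2:1), 0 °C to rt
Reagents that add atoms: none
Why: Barbier allylation with γ-attack of the butenolide-derived allylzinc through a closed chair transition state forms C6–C7 and the α-methylene lactone: the aldehyde adds to C7 anti to the C8 side chain (trans lactone) with its residue equatorial (C6 as in the target), and zinc held between the carbonyl and epoxide oxygens turns H5 toward the nucleophile, reinforcing that face.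

Step 11
Reactants: 17 the hydroxy lactone from step 10; 15 (2Z)-2-methylbut-2-enoic 2,4,6-trichlorobenzoic anhydride
Product: 18 (S)-[(2S,3R)-2-(2-iodoprop-2-en-1-yl)-4-methylidene-5-oxooxolan-3-yl][(2R,3R)-3-methyl-3-{3-[(triethylsilyl)oxy]propyl}oxiran-2-yl]methyl (2Z)-2-methylbut-2-enoate
Conditions: 15 (3 equiv), Et3N (1 equiv), toluene, 80 °C, no DMAP
Reagents that add atoms: none
Why: Yamaguchi-type O-acylation at the unhindered angeloyl carbonyl of the mixed anhydride without acyl-transfer catalyst avoids Z-to-E isomerisation to the tiglate, and C6 keeps its configuration because only the O–H bond reacts.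

Step 12
Reactants: 18 the angelate from step 11
Product: 19 (S)-[(2S,3R)-2-(2-iodoprop-2-en-1-yl)-4-methylidene-5-oxooxolan-3-yl][(2R,3R)-3-methyl-3-(3-oxopropyl)oxiran-2-yl]methyl (2Z)-2-methylbut-2-enoate
Conditions: (COCl)2, DMSO, CH2Cl2, −78 to −40 °C; then Et3N, −78 to 0 °C
Reagents that add atoms: none
Why: Under Swern conditions a primary triethylsilyl ether is cleaved by the chlorosulfonium salt and oxidised in the same operation to the aldehyde, and the epoxide, esters and alkenyl iodide are inert.

Step 13
Reactants: 19 the seco-aldehyde from step 12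
Product: 20 (1S,4R,5R,6S,7R,8S)-4,5-epoxy-1-hydroxy-6-[(2Z)-2-methylbut-2-enoyloxy]germacra-10(14),11(13)-dien-12,8-olide
Conditions: CrCl2 (20 mol%), chiral oxazoline–sulfonamide ligand (22 mol%, antipode that delivers 1S), proton sponge (22 mol%), NiCl2·(2,9-dimethyl-1,10-phenanthroline) (5 mol%), Mn powder (2 equiv), Cp2ZrCl2 (1.5 equiv), LiCl (2 equiv), MeCN, rt, slow addition of 19 (final 2 mM)
Reagents that add atoms: none
Why: Nozaki–Hiyama–Kishi macrocyclisation in which zerovalent nickel inserts into the C10–I bond, transmetalation gives a carbonyl-selective alkenyl species of trivalent chromium that adds to the C1 aldehyde and closes the ten-membered ring, the sulfonamide-bound chromium choosing the aldehyde face (1S) while Mn and Cp2ZrCl2 turn the chromium over.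

**Compound list**

1 | (1-bromoethenyl)trimethylsilane | C=C(Br)[Si](C)(C)C | starting material
2 | but-3-en-1-ylmagnesium bromide | C=CCC[Mg]Br | starting material
3 | trimethyl(hexa-1,5-dien-2-yl)silane | C=CCCC(=C)[Si](C)(C)C | intermediate
4 | 2-(bromomethyl)prop-2-enoic acid | C=C(CBr)C(=O)O | starting material
5 | (3S)-5-(trimethylsilyl)hexa-1,5-dien-3-yl 2-(bromomethyl)prop-2-enoate | C=C[C@H](CC(=C)[Si](C)(C)C)OC(=O)C(=C)CBr | intermediate
6 | (5S)-3-(bromomethyl)-5-[2-(trimethylsilyl)prop-2-en-1-yl]furan-2(5H)-one | O=C1O[C@@H](CC(=C)[Si](C)(C)C)C=C1CBr | intermediate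
7 | (5S)-3-(bromomethyl)-5-(2-iodoprop-2-en-1-yl)furan-2(5H)-one | O=C1O[C@@H](CC(I)=C)C=C1CBr | intermediate
8 | pent-4-yn-1-ol | C#CCCCO | starting material
9 | triethyl(pent-4-yn-1-yloxy)silane | C#CCCCO[Si](CC)(CC)CC | intermediate
10 | dimethyl{(1E)-2-methyl-5-[(triethylsilyl)oxy]pent-1-en-1-yl}alumane | CC[Si](CC)(CC)OCCC/C(C)=C/[Al](C)C | intermediate (not isolated)
11 | (2E)-3-methyl-6-[(triethylsilyl)oxy]hex-2-en-1-ol | CC[Si](CC)(CC)OCCC/C(C)=C/CO | intermediate
12 | [(2R,3R)-3-methyl-3-{3-[(triethylsilyl)oxy]propyl}oxiran-2-yl]methanol | CC[Si](CC)(CC)OCCC[C@@]1(C)O[C@@H]1CO | intermediate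
13 | (2S,3R)-3-methyl-3-{3-[(triethylsilyl)oxy]propyl}oxirane-2-carbaldehyde | CC[Si](CC)(CC)OCCC[C@@]1(C)O[C@@H]1C=O | intermediate
14 | angelic acid, (2Z)-2-methylbut-2-enoic acid | C/C=C(/C)C(=O)O | starting material
15 | (2Z)-2-methylbut-2-enoic 2,4,6-trichlorobenzoic anhydride | C/C=C(/C)C(=O)OC(=O)c1c(Cl)cc(Cl)cc1Cl | intermediate
16 | bromido{[(5S)-5-(2-iodoprop-2-en-1-yl)-2-oxo-2,5-dihydrofuran-3-yl]methyl}zinc | Br[Zn]CC1=C[C@H](CC(I)=C)OC1=O | intermediate (not isolated)
17 | (4S,5S)-4-{(S)-hydroxy[(2R,3R)-3-methyl-3-{3-[(triethylsilyl)oxy]propyl}oxiran-2-yl]methyl}-5-(2-iodoprop-2-en-1-yl)-3-methylideneoxolan-2-one | C=C1C(=O)O[C@@H](CC(I)=C)[C@@H]1[C@H](O)[C@H]2O[C@]2(C)CCCO[Si](CC)(CC)CC | intermediate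
18 | (S)-[(2S,3R)-2-(2-iodoprop-2-en-1-yl)-4-methylidene-5-oxooxolan-3-yl][(2R,3R)-3-methyl-3-{3-[(triethylsilyl)oxy]propyl}oxiran-2-yl]methyl (2Z)-2-methylbut-2-enoate | C=C1C(=O)O[C@@H](CC(I)=C)[C@@H]1[C@H](OC(=O)/C(C)=C\C)[C@H]2O[C@]2(C)CCCO[Si](CC)(CC)CC | intermediate
19 | (S)-[(2S,3R)-2-(2-iodoprop-2-en-1-yl)-4-methylidene-5-oxooxolan-3-yl][(2R,3R)-3-methyl-3-(3-oxopropyl)oxiran-2-yl]methyl (2Z)-2-methylbut-2-enoate | C=C1C(=O)O[C@@H](CC(I)=C)[C@@H]1[C@H](OC(=O)/C(C)=C\C)[C@H]2O[C@]2(C)CCC=O | intermediate
20 | (1S,4R,5R,6S,7R,8S)-4,5-epoxy-1-hydroxy-6-[(2Z)-2-methylbut-2-enoyloxy]germacra-10(14),11(13)-dien-12,8-olide | C=C1C(=O)O[C@H]2CC(=C)[C@@H](O)CC[C@@]3(C)O[C@@H]3[C@@H](OC(=O)/C(C)=C\C)[C@H]12 | target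

**Step count**

Total: 13 steps. Longest linear sequence: 8 steps (steps 1–4 then 10–13, or equally steps 5–8 then 10–13), which is 8/13 of the total.

**Three steps most likely to fail**

Step 2 (the proposed new C–H acyloxylation). Risks are insufficient enantioselectivity, competing diene formation from the π-allyl intermediate, and self-alkylation of acid 4 through its allylic bromide. The fallback uses known chiral-pool chemistry; it sets out from compound 1 and comes back to the route at compound 5. Magnesium insertion into 1 gives [1-(trimethylsilyl)ethenyl]magnesium bromide F1. This opens commercial (S)-epichlorohydrin (ClC[C@@H]1CO1, five non-hydrogen atoms) at the epoxide terminus under CuI catalysis (THF, −40 to 0 °C) to give (2S)-1-chloro-4-(trimethylsilyl)pent-4-en-2-ol F2. Excess dimethylsulfonium methylide (Me3SI, n-BuLi, THF, −20 °C to rt) first closes F2 to (2S)-2-[2-(trimethylsilyl)prop-2-en-1-yl]oxirane F3 and then, in the same flask, opens it at the terminus and eliminates to (3S)-5-(trimethylsilyl)hexa-1,5-dien-3-ol F4. Steglich esterification of F4 with acid 4 (DCC, catalytic DMAP, CH2Cl2, 0 °C) gives 5 with C8 taken from the chiral pool.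

Step 10 (Barbier union with the epoxy aldehyde). The butenolide-controlled chair transition state and the intrinsic non-chelated (Felkin-type) preference of the α,β-epoxy aldehyde point to opposite C6 epimers. The planned selectivity therefore depends on zinc chelation by the epoxide oxygen. The epoxy aldehyde may also rearrange, or the zinc alkoxide may translactonise. The fallback removes the stereocentres from the aldehyde partner; it sets out from compound 11 (with compound 7) and comes back at compound 17. MnO2 oxidation of 11 gives the achiral enal (2E)-3-methyl-6-[(triethylsilyl)oxy]hex-2-enal F5. The same zinc Barbier reaction with 7 (through 16) then gives (4S,5S)-4-{(1R,2E)-1-hydroxy-3-methyl-6-[(triethylsilyl)oxy]hex-2-en-1-yl}-5-(2-iodoprop-2-en-1-yl)-3-methylideneoxolan-2-one F6, with C6 and C7 set by the butenolide alone. Hydroxyl-directed epoxidation of F6 with buffered mCPBA (NaHCO3, CH2Cl2, 0 °C) is threo-selective because the C15 methyl is cis to C6 and A(1,3) strain fixes the carbinol rotamer; it delivers 17 with the C4, C5 and C6 configuration of the target.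

Step 13 (macrocyclisation). Risks are slow catalytic turnover at high dilution and insufficient or inverted control at C1. The fallback separates ring closure from control of C1; it sets out from compound 19 and comes back at compound 20. Substrate-controlled ring closure with stoichiometric CrCl2 and catalytic NiCl2 in DMSO at 3 mM gives the C1 epimer (1R,4R,5R,6S,7R,8S)-4,5-epoxy-1-hydroxy-6-[(2Z)-2-methylbut-2-enoyloxy]germacra-10(14),11(13)-dien-12,8-olide F7, alone or mixed with 20. Dess–Martin oxidation of this material (NaHCO3, CH2Cl2) gives the exocyclic enone (4R,5R,6S,7R,8S)-4,5-epoxy-6-[(2Z)-2-methylbut-2-enoyloxy]-1-oxogermacra-10(14),11(13)-dien-12,8-olide F8. Corey–Bakshi–Shibata reduction of F8 with the (R)-methyl oxazaborolidine and catecholborane (toluene, −78 °C) treats the alkenyl branch as the large group and gives the (1S)-alcohol 20.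

**Further compounds**

F1 | step 2 | [1-(trimethylsilyl)ethenyl]magnesium bromide | C=C([Mg]Br)[Si](C)(C)C
F2 | step 2 | (2S)-1-chloro-4-(trimethylsilyl)pent-4-en-2-ol | ClC[C@@H](O)CC(=C)[Si](C)(C)C
F3 | step 2 | (2S)-2-[2-(trimethylsilyl)prop-2-en-1-yl]oxirane | C=C(C[C@H]1CO1)[Si](C)(C)C
F4 | step 2 | (3S)-5-(trimethylsilyl)hexa-1,5-dien-3-ol | C=C[C@@H](O)CC(=C)[Si](C)(C)C
F5 | step 10 | (2E)-3-methyl-6-[(triethylsilyl)oxy]hex-2-enal | CC[Si](CC)(CC)OCCC/C(C)=C/C=O
F6 | step 10 | (4S,5S)-4-{(1R,2E)-1-hydroxy-3-methyl-6-[(triethylsilyl)oxy]hex-2-en-1-yl}-5-(2-iodoprop-2-en-1-yl)-3-methylideneoxolan-2-one | C=C1C(=O)O[C@@H](CC(I)=C)[C@@H]1[C@H](O)/C=C(\C)CCCO[Si](CC)(CC)CC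
F7 | step 13 | (1R,4R,5R,6S,7R,8S)-4,5-epoxy-1-hydroxy-6-[(2Z)-2-methylbut-2-enoyloxy]germacra-10(14),11(13)-dien-12,8-olide | C=C1C(=O)O[C@H]2CC(=C)[C@H](O)CC[C@@]3(C)O[C@@H]3[C@@H](OC(=O)/C(C)=C\C)[C@H]12
F8 | step 13 | (4R,5R,6S,7R,8S)-4,5-epoxy-6-[(2Z)-2-methylbut-2-enoyloxy]-1-oxogermacra-10(14),11(13)-dien-12,8-olide | C=C1C(=O)O[C@H]2CC(=C)C(=O)CC[C@@]3(C)O[C@@H]3[C@@H](OC(=O)/C(C)=C\C)[C@H]12
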